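## Retrosynthetic overview

Positions follow the cyclohexenone of the target: C1 ketone, C2 (bearing C7H2–O-tigloyl), C3 (=CH), C4 (O-tigloyl), C5 (isopropyl), C6 (acetoxy). The three esters go on last, and C7 comes from formaldehyde by a Morita–Baylis–Hillman reaction.
The key disconnection cuts C1–C6 and C4–C5 together. This splits the core into furan-2(5H)-one (C1–C4 with O1 and O4) and the Z-enol of 3-methylbutanal (C5, C6, isopropyl, O6), held together by one di-tert-butylsilyl group.
Two structural features make this possible. C1 and C4 both carry oxygen and flank the C2=C3 double bond, so the 4-oxy-enone is a ring-opened 2-oxyfuran cycloadduct whose furan oxygen once bridged C1 and C4. O1 and O6 are vicinal, so an O–Si–O link can tie diene and dienophile through a five-membered 1,3,2-dioxasilolane.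
Order of rings: the furan forms by enolisation. The key step then closes the carbocycle, the oxygen bridge and the dioxasilolane together. The bridge opens to the enone with a six-membered 1,3,2-dioxasilinane across O4/O6, which is cleaved later.
Relative configuration at C4/C5 comes from the cycloaddition and C6 from equilibration. Absolute configuration comes from a lipase resolution of the C6 acetate.

Key step: step 2

Remark: compounds 6 to 12 are racemic. Their SMILES show the enantiomer that is kept in step 7.

## Route

Step 1
Reactants: 1 furan-2(5H)-one; 2 di-tert-butylsilyl bis(trifluoromethanesulfonate); 3 3-methylbutanal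
Product: 5 di-tert-butyl(furan-2-yloxy)[(Z)-3-methylbut-1-en-1-yloxy]silane, via furyloxysilyl triflate 4 (not isolated)
Conditions: 2, Et3N, CH2Cl2, −78 to 0 °C, slow addition of 1; then 3, Et3N, 0 °C to rt
Reagents that add atoms: none
Why: Two successive soft enolisations with a silyl triflate and an amine (the standard O-silylation route to 2-silyloxyfurans and aldehyde enol silanes) should work because the first substitution leaves a much more hindered Si–OTf that waits for the aldehyde, and deprotonation of the O-silylated aldehyde through the conformer with the alkyl chain eclipsing C=O should give the Z-enol ether; no stereocentre is formed.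

Step 2
Reactants: 5 di-tert-butyl(furan-2-yloxy)[(Z)-3-methylbut-1-en-1-yloxy]silane
Product: 7 racemic all-cis 3,3-di-tert-butyl-9-isopropyl-2,4-dioxa-3-silabicyclo[3.3.1]non-6-en-8-one (the 4,6-O-silylene of 4,6-dihydroxy-5-isopropylcyclohex-2-enone), via oxa-bridged cycloadduct 6 (not isolated)
Conditions: toluene (high dilution), BHT, 2,6-di-tert-butylpyridine (cat.), sealed tube, 170 °C
Reagents that add atoms: none
Why: Proposed new method: heating should bring furan carbons C2 and C5 of 5 and the Z-enol ether held three atoms away into an intramolecular Diels–Alder reaction that forms the C1–C6 and C4–C5 bonds of the cyclohexenone in one concerted suprafacial event, after which the strained silyl ketal 6 collapses because its oxygen bridge lies next to silicon and takes it over (1,3 O-to-O silyl shift), freeing the C1 ketone and making the sequence irreversible. The closest known reaction types are the intramolecular furan Diels–Alder reactions of 2-amino- and 2-oxy-substituted furans with unactivated alkenes on three-atom tethers that are driven by opening of the oxygen bridge, temporary silicon-tethered Diels–Alder reactions, and the silyl-shift ring opening of 2-silyloxyfuran cycloadducts; what is new is an enol ether as dienophile bound through an O–Si–O link. Ring closure: the six-membered carbocycle closes by [4+2] cycloaddition, the five-membered 1,3,2-dioxasilolane of 6 closes with the C1–C6 bond (type 1 tether, exo), and the six-membered 1,3,2-dioxasilinane of 7 closes by silyl transfer from O1 to the former furan oxygen on C4. Stereocontrol: O4 is the former bridge oxygen, the short tether reaches only the exo position so that O6 is syn to the bridge, and the Z geometry carries the isopropyl group to the exo side as well, which gives the all-cis C4/C5/C6 array, as a racemate because 5 is achiral. The step needs regiocontrol, which the tether enforces (C6 can only meet C1), and enough reactivity from two donor-substituted partners, which is to come from intramolecularity, the low aromatic stabilisation of a 2-silyloxyfuran, the angle compression by the two tert-butyl groups and the irreversible collapse of 6.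

Step 3
Reactants: 7 silylene-bridged enone
Product: 8 racemic 7-(hydroxymethyl) derivative of 7 (hydroxymethyl on C2 of the enone)
Conditions: formalin (37 % aq), DMAP (cat.), THF, rt
Reagents that add atoms: formaldehyde, C=O
Why: Morita–Baylis–Hillman reaction, routine for cyclohex-2-enones including 4-oxygenated ones, should work here because the silylene masks both secondary oxygens and a bridgehead enolate at C6 is geometrically impossible, so no stereocentre is touched.

Step 4
Reactants: 8 hydroxymethyl enone
Product: 9 racemic primary tiglate of 8
Conditions: tigloyl chloride, Et3N, DMAP (cat.), CH2Cl2, 0 °C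
Reagents that add atoms: tigloyl chloride, C/C=C(\C)C(Cl)=O
Why: DMAP-catalysed acylation (nucleophilic acyl substitution) of the only free hydroxyl, a primary allylic one, should be clean and leaves all stereocentres untouched.

Step 5
Reactants: 9 primary tiglate with silylene
Product: 10 racemic (4S,5S,6S)-4,6-dihydroxy-5-isopropyl-2-(tigloyloxymethyl)cyclohex-2-en-1-one (all-cis diol)
Conditions: HF·pyridine, THF, 0 °C (polypropylene vessel)
Reagents that add atoms: none
Why: Fluoride cleavage of a di-tert-butylsilylene acetal under buffered acidic conditions is standard and should spare the ester, the enone and the three stereocentres.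

Step 6
Reactants: 10 all-cis diol
Product: 12 racemic (4S,5S,6R)-6-acetoxy-4-hydroxy-5-isopropyl-2-(tigloyloxymethyl)cyclohex-2-en-1-one, via C6-epimerised ketol 11 (not isolated)
Conditions: Et3N (0.5 equiv), CH2Cl2, rt; then pyridine, Ac2O (1 equiv), −20 °C
Reagents that add atoms: acetic anhydride, CC(=O)OC(C)=O
Why: Amine-catalysed enolisation of the alpha-ketol (through the enediol) should move C6 to the thermodynamic configuration, O6 equatorial and trans to isopropyl, because this removes the syn-diaxial O4/O6 contact while conjugation keeps the carbonyl at C1, and the following kinetic acetylation should take the equatorial C6 hydroxyl ahead of the pseudoaxial C4 hydroxyl, the same order of rates as menthol against neomenthol.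

Step 7
Reactants: 12 racemic monoacetate
Product: 13 (4S,5S,6R)-6-acetoxy-4-hydroxy-5-isopropyl-2-(tigloyloxymethyl)cyclohex-2-en-1-one as single enantiomer
Conditions: Candida rugosa lipase, phosphate buffer pH 7/MTBE, 30 °C, stopped just past half conversion
Reagents that add atoms: none
Why: Enzymatic kinetic resolution by enantioselective ester hydrolysis is established for 6-acetoxycyclohex-2-enones and for menthyl acetate, and by the empirical size rule for lipases the antipode, whose C6/C5 array matches (−)-menthyl acetate, should be hydrolysed while the (4S,5S,6R)-acetate is left, which fixes the absolute configuration of all three stereocentres at once.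

Step 8
Reactants: 13 enantiopure monoacetate
Product: 14 target, (4S,5S,6R)-6-acetoxy-5-isopropyl-4-(tigloyloxy)-2-(tigloyloxymethyl)cyclohex-2-en-1-one
Conditions: tigloyl chloride, Et3N, DMAP (cat.), CH2Cl2, 0 °C to rt
Reagents that add atoms: tigloyl chloride, C/C=C(\C)C(Cl)=O
Why: DMAP-catalysed acylation of the last free hydroxyl proceeds with retention at C4, and C6, the only base-labile centre, already has its thermodynamic configuration, so nothing can be scrambled.

## Compound list

1 | furan-2(5H)-one | O=C1C=CCO1 | starting material
2 | di-tert-butylsilyl bis(trifluoromethanesulfonate) | CC(C)(C)[Si](OS(=O)(=O)C(F)(F)F)(OS(=O)(=O)C(F)(F)F)C(C)(C)C | starting material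
3 | 3-methylbutanal | CC(C)CC=O | starting material
4 | di-tert-butyl(furan-2-yloxy)silyl trifluoromethanesulfonate (not isolated) | CC(C)(C)[Si](Oc1ccco1)(OS(=O)(=O)C(F)(F)F)C(C)(C)C | intermediate
5 | di-tert-butyl(furan-2-yloxy)[(Z)-3-methylbut-1-en-1-yloxy]silane | CC(C)/C=C\O[Si](Oc1ccco1)(C(C)(C)C)C(C)(C)C | intermediate
6 | oxa-bridged cycloadduct: 7-oxanorbornene with O–Si–O ring fused exo at the ketal bridgehead, isopropyl exo (racemic, not isolated) | CC(C)[C@H]1[C@@H]2C=C[C@]3(O2)O[Si](C(C)(C)C)(C(C)(C)C)O[C@@H]13 | intermediate
7 | all-cis 3,3-di-tert-butyl-9-isopropyl-2,4-dioxa-3-silabicyclo[3.3.1]non-6-en-8-one (racemic) | O=C1C=C[C@@H]2O[Si](C(C)(C)C)(C(C)(C)C)O[C@H]1[C@H]2C(C)C | intermediate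
8 | 7-(hydroxymethyl) derivative of 7 (racemic) | O=C1C(CO)=C[C@@H]2O[Si](C(C)(C)C)(C(C)(C)C)O[C@H]1[C@H]2C(C)C | intermediate
9 | primary tiglate of 8 (racemic) | O=C1C(COC(=O)/C(C)=C/C)=C[C@@H]2O[Si](C(C)(C)C)(C(C)(C)C)O[C@H]1[C@H]2C(C)C | intermediate
10 | (4S,5S,6S)-4,6-dihydroxy-5-isopropyl-2-(tigloyloxymethyl)cyclohex-2-en-1-one, all-cis (racemic) | C/C=C(\C)C(=O)OCC1=C[C@H](O)[C@H](C(C)C)[C@H](O)C1=O | intermediate
11 | (4S,5S,6R)-4,6-dihydroxy-5-isopropyl-2-(tigloyloxymethyl)cyclohex-2-en-1-one, 5,6-trans (racemic, not isolated) | C/C=C(\C)C(=O)OCC1=C[C@H](O)[C@H](C(C)C)[C@@H](O)C1=O | intermediate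
12 | (4S,5S,6R)-6-acetoxy-4-hydroxy-5-isopropyl-2-(tigloyloxymethyl)cyclohex-2-en-1-one (racemic) | C/C=C(\C)C(=O)OCC1=C[C@H](O)[C@H](C(C)C)[C@@H](OC(C)=O)C1=O | intermediate
13 | (4S,5S,6R)-6-acetoxy-4-hydroxy-5-isopropyl-2-(tigloyloxymethyl)cyclohex-2-en-1-one (single enantiomer) | C/C=C(\C)C(=O)OCC1=C[C@H](O)[C@H](C(C)C)[C@@H](OC(C)=O)C1=O | intermediate
14 | (4S,5S,6R)-6-acetoxy-5-isopropyl-4-(tigloyloxy)-2-(tigloyloxymethyl)cyclohex-2-en-1-one | C/C=C(\C)C(=O)OCC1=C[C@H](OC(=O)/C(C)=C/C)[C@H](C(C)C)[C@@H](OC(C)=O)C1=O | target

## Step count and risks

Total step count: 8. Longest linear sequence: 8 steps (from 1).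

**Step 2.** The cycloaddition may be too slow because both partners are donor-substituted. Thermal Z/E isomerisation of the enol ether or loss of the silyl link could then overtake ring formation.
- The fallback uses known chemistry and runs from 1 back to 12. The two bonds are made one after the other by the anionic counterpart, a Michael addition followed by a Dieckmann condensation (the aliphatic form of the Hauser–Kraus annulation).
- 1 and tert-butyl (E)-4-methylpent-2-enoate with KOtBu in THF should react by gamma-selective vinylogous Michael addition. Closure of the ester enolate on the lactone carbonyl then gives tert-butyl 5-hydroxy-6-isopropyl-2-oxocyclohex-3-ene-1-carboxylate F1.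
- CF3CO2H followed by gentle warming removes the ester carbon and gives cis-4-hydroxy-5-isopropylcyclohex-2-en-1-one F2. The 4,5-trans isomer is removed by chromatography.
- Morita–Baylis–Hillman hydroxymethylation as in step 3 gives cis-4-hydroxy-2-(hydroxymethyl)-5-isopropylcyclohex-2-en-1-one F3.
- Selective acylation of the primary hydroxyl with tigloyl chloride gives cis-4-hydroxy-5-isopropyl-2-(tigloyloxymethyl)cyclohex-2-en-1-one F4.
- Alpha'-acetoxylation of the enone with Mn(OAc)3 in refluxing benzene, which enters anti to the isopropyl group, gives 12.

**Step 1.** Double substitution of silicon by the same partner, or poor control of the enol ether geometry, would feed the wrong C5 epimer into step 2.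
- The fallback runs from 3 back to 5. The order of attachment is reversed and a preformed enolate of defined geometry is used.
- 3 with Me3SiCl, NaI and Et3N in MeCN gives (Z)-trimethyl(3-methylbut-1-en-1-yloxy)silane F5, which is freed from its E isomer by fractional distillation.
- MeLi in Et2O converts F5 with retention of geometry into lithium (Z)-3-methylbut-1-en-1-olate F6.
- Addition of F6 to 2 at −78 °C gives di-tert-butyl[(Z)-3-methylbut-1-en-1-yloxy]silyl trifluoromethanesulfonate F7.
- 1 and Et3N then complete 5.

**Step 7.** The lipase may not accept the hindered acetate, may discriminate poorly between the antipodes, or may attack the primary tiglate.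
- The fallback runs from 12 back to 13 and is a classical resolution through covalent diastereomers at the free C4 hydroxyl.
- 12 and (R)-1-phenylethyl isocyanate (DMAP, toluene) give two carbamates. These are the C4 (R)-1-phenylethylcarbamate of the (4S,5S,6R) series F8 and the C4 (R)-1-phenylethylcarbamate of the (4R,5R,6S) series F9. They are separated by chromatography or crystallisation.
- HSiCl3 and Et3N in CH2Cl2 cleave F8 without touching the esters and give 13.

Further compounds
F1 | step 2 | tert-butyl 5-hydroxy-6-isopropyl-2-oxocyclohex-3-ene-1-carboxylate (5,6-cis, racemic, C1 labile) | O=C1C=C[C@H](O)[C@H](C(C)C)C1C(=O)OC(C)(C)C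
F2 | step 2 | cis-4-hydroxy-5-isopropylcyclohex-2-en-1-one (racemic) | O=C1C=C[C@H](O)[C@H](C(C)C)C1
F3 | step 2 | cis-4-hydroxy-2-(hydroxymethyl)-5-isopropylcyclohex-2-en-1-one (racemic) | O=C1C(CO)=C[C@H](O)[C@H](C(C)C)C1
F4 | step 2 | cis-4-hydroxy-5-isopropyl-2-(tigloyloxymethyl)cyclohex-2-en-1-one (racemic) | C/C=C(\C)C(=O)OCC1=C[C@H](O)[C@H](C(C)C)CC1=O
F5 | step 1 | (Z)-trimethyl(3-methylbut-1-en-1-yloxy)silane | CC(C)/C=C\O[Si](C)(C)C
F6 | step 1 | lithium (Z)-3-methylbut-1-en-1-olate | CC(C)/C=C\[O-].[Li+]
F7 | step 1 | di-tert-butyl[(Z)-3-methylbut-1-en-1-yloxy]silyl trifluoromethanesulfonate | CC(C)/C=C\O[Si](OS(=O)(=O)C(F)(F)F)(C(C)(C)C)C(C)(C)C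
F8 | step 7 | C4 (R)-1-phenylethylcarbamate of the (4S,5S,6R) series | C/C=C(\C)C(=O)OCC1=C[C@H](OC(=O)N[C@H](C)c2ccccc2)[C@H](C(C)C)[C@@H](OC(C)=O)C1=O
F9 | step 7 | C4 (R)-1-phenylethylcarbamate of the (4R,5R,6S) series | C/C=C(\C)C(=O)OCC1=C[C@@H](OC(=O)N[C@H](C)c2ccccc2)[C@@H](C(C)C)[C@H](OC(C)=O)C1=O
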